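I decide to read both runs on one clock rather than by the hour.

| flask | left-handed substrate | right-handed substrate | reagent | free catalyst | racemization catalyst | remark | time |
|---|---|---|---|---|---|---|---|
| south-east | 0.10 M | 0.10 M | 0.20 M | 0.20 mM | 0.20 mM | the very flask that is asked about, followed so far |  |
| north-east | 0.10 M | 0.10 M | 0.20 M | 0.30 mM | 0.20 mM | run made earlier |  |
| flask | 0.10 M | 0.10 M | 0.200 M | 0.20 mM | 0.20 mM |  | 3.0 d |

| run | time / h | left-handed product / % | left-handed substrate / % |
|---|---|---|---|
| south-east | 0.500 | 2.5 | 47.3 |
| south-east | 1.33 | 6.1 | 44.4 |
| south-east | 2.50 | 12.0 | 38.4 |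
| south-east | 4.00 | 19.0 | 32.0 |
| south-east | 5.00 | 22.0 | 30.7 |
| south-east | 6.00 | 24.0 | 28.5 |
| south-east | 8.00 | 27.8 | 25.4 |
| north-east | 2.50 | 17.5 | 36.4 |
| north-east | 4.00 | 21.5 | 30.0 |
| north-east | 5.00 | 26.5 | 25.4 |
| north-east | 8.00 | 32.8 | 22.0 |
| north-east | 12.0 | 38.4 | 15.3 |
| north-east | 20.0 | 45.7 | 9.9 |
| north-east | 30.0 | 50.6 | 9.1 |

(scatter of a reading: 1 percentage point)

- amount of left-handed product in percent of the left-handed substrate and right-handed substrate together charged, at 15 h, 40 h and 3.0 d

- free catalyst is single-handed; left-handed substrate and right-handed substrate are mirror images of each other, charged as a racemate, each of them at the stated concentration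

The two runs differ in free catalyst: 0.20 mM in the south-east flask, 0.30 mM in the north-east run. At 2.50 h the north-east run reads 1.46 times the left-handed product of the south-east flask, close to the catalyst ratio of 1.50. But at 8.00 h the same product ratio is 1.18. So does the catalyst count or not?

It counts, on another clock. I define the clock factor f as the free catalyst of the south-east flask over that of the north-east run: 0.667. My rule says that, with the other charges equal, time t in the south-east flask reads like time f·t in the north-east run. So 8.00 h becomes 5.34 h, and interpolating the north-east readings gives 27.2 %. The south-east flask reads 27.8 % there, with a scatter of 1 percentage point. The small ratio at 8.00 h is then the north-east run standing further along one slowing curve. The racemization catalyst is equal in both runs and doesn't rescale, so the rule is an approximation.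

Now I reckon the flask. 15 h maps to 10.0 h and gives 35.6 %. 40 h maps to 26.7 h and gives 49.0 %. 3.0 d maps to 48.0 h, past the last reading at 30.0 h. I bracket it between that reading, 50.6 %, and its last slope continued, 59.4 %.

The forecast says 37 %, 49 % and 54 %, and it reads the fall of its rate constant as one that “suggests catalyst death”.

The flask gives 36.2 %, 49.0 % and 54.5 %.

    reagent + free catalyst + left-handed substrate → free catalyst + left-handed product (k = 52.0 /M²/min)
    reagent + free catalyst + right-handed substrate → free catalyst + right-handed product (k = 25.0 /M²/min)
    left-handed substrate + racemization catalyst ⇌ right-handed substrate + racemization catalyst, rate k3*[racemization catalyst]*[left-handed substrate] forward; the back reaction follows from the equilibrium constant (k = 3.90 /M/min)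
    free catalyst → spent catalyst (k = 1.90 × 10⁻⁶ /min)

On the clock with f at 0.667, my 35.6 % stands against 36.2 %, my 49.0 % against 49.0 %, and the value at 3.0 d lies inside my bracket. At 0.342 d the left-handed substrate has a half-life of 0.40 d by its step to left-handed product, and the right-handed substrate has 0.84 d by its step to right-handed product, a selectivity factor of 2.10. At 3.00 d the flask holds 54.5 % left-handed product and 32.0 % right-handed product, with 99.2 % of the catalyst still free catalyst.

The readings were computed for substances that don't exist; noise was put on by code.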